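(All constants are invented; the run is a simulation.)

In the early seconds of the flask, spent carrier turned fresh while the impurity began to take fresh carrier away for good, so I asked first what stayed at work.

    crystals ⇌ product, rate k1*(cs1 - [product]) while solid is left; crystals form when [product] > cs1 (cs1 = 0.29 mM, k1 = 0.40 /s)
    spent carrier + salt in the second phase ⇌ fresh carrier + spent salt in the second phase (K2 = 1.4, k2 = 2000 /M/s)
    substrate + fresh carrier → product + spent carrier (k3 = 2200 /M/s)
    fresh carrier + impurity → spent catalyst (k4 = 53000 /M/s)

substrate 1.0 mM; salt in the second phase 1.00 mM; spent carrier 10 µM; impurity 4.1 µM; time 1.0 min; volume of the second phase over the first 0.25

- what is said of product includes crystals
- in the second phase: salt in the second phase, spent salt in the second phase; everything else is in the first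
- charges count per volume of the first phase; a concentration in a rate is the amount of a species over the volume of its own phase; every rate counts per litre of the first phase
- crystals is a solid; its amount is given per volume of the solution
- run time (flask): 1.0 min

- how much product and crystals together there is at 1.0 min, in percent of the substrate charged
- the change that raises the amount of product and crystals together at 1.0 min, in percent of the substrate charged most ("none" if none brings more than 2 percentage points) (south-east / south-west / north-east / none)
- amount of product and crystals together at 1.0 min, in percent of the substrate charged, after south-east

I went through the given numbers in turn, in fractions of the charge, to see which had to be known well. The solubility and the dissolution coefficient dropped out first: the turnover step has no product on its left and the sum asked for counts crystals with product, so neither entered my reckoning. The impurity and the carrier charge came next, and both mattered. With a half-life of 2.22 s against the run of 60 s, the impurity should take its full toll early and leave 59.0% of the carrier live, so each percent of error in the carrier charge moved the live carrier by 1.69 percent. The split of live carrier mattered less. I took mid-run, with 80.0% of the substrate left and 0.200 mM of spent salt formed. There the pseudo-first-order constants were 6.40 /s for the exchange with salt, 1.76 /s for the turnover, which is slower, and 1.14 /s for the way back, so 68.8% of the live carrier stood fresh.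

The rule I carried was the decades of substrate decay, the turnover constant times live carrier times fresh share times time, over 2.3: 0.233. That gave 41.5% and, after south-east, 41.5%. Doubling the salt raised the fresh share to 83.2%, which gave 47.7%, so I chose south-west.

The forecast gave 41%, 41% after south-east and south-west as the best change, holding that “Crystallisation only shifts product between solution and solid”.

The simulation gave 41.2%, 41.2% after south-east, and south-west with 6.6 percentage points gained. The forward exchange half-life as charged, 0.087 s, was shorter than the turnover half-life of 0.32 s. At 1.00 min the flask held fresh carrier at 32.9% of the catalyst charged, beside spent carrier at 26.1%. Its 58.8% of substrate left reads 0.231 decades against my 0.233. The neighbour flask with 0.025 mM of spent carrier had 1.20 decades on offer at full fresh share, and its 26.7% of substrate left reads 0.574, a mean fresh share of 47.8%.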